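**Retrosynthetic overview**
- Target ⇒ threefold O‑desilylation of its tris‑TBS ether. The (Z)‑feruloyl C=C comes from an Ando‑type Horner–Wadsworth–Emmons reaction of a C9' diphenylphosphonoacetate with O‑TBS‑vanillin; the (E)‑coumaroyl ester comes from acylation of C9–OH.
- C9–OH ⇒ ozonolysis/borane reduction of a 3‑(E)‑propenyl group; C9'–OH ⇒ reduction of a methyl propanoate side chain.
- Dihydrofuran ring (the only ring made; rings A and B are bought) ⇒ acid closure of an o‑hydroxyaryl benzylic silyl ether, 2,3‑trans, C2 set by C3.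
- C3–C3a bond and the C3 stereocentre ⇒ aromatic Claisen [3,3] rearrangement of an (S)‑configured (E)‑allyl aryl ether with 1,3‑chirality transfer.
- Allyl aryl ether ⇒ hydrozirconation/zinc transmetalation/addition to O‑TBS‑vanillin of the aryl propargyl ether made by Mitsunobu inversion of (R)‑but‑3‑yn‑2‑ol with methyl dihydroferulate.

Assumption: (diphenoxyphosphoryl)acetic acid, O‑TBS‑vanillin and (R)‑but‑3‑yn‑2‑ol are taken as catalogue reagents (TBS = tert‑butyldimethylsilyl).

**Route**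

Step 1
Reactants: 1 methyl 3-(4-hydroxy-3-methoxyphenyl)propanoate; 2 (R)-but-3-yn-2-ol
Product: 3 methyl 3-{4-[(2S)-but-3-yn-2-yloxy]-3-methoxyphenyl}propanoate
Conditions: PPh3, DIAD, THF, 0 °C to rt
Reagents that add atoms: none
Why: Mitsunobu etherification of the phenol (pKa about 10) proceeds by SN2 displacement with clean inversion at the propargylic carbinol, so the bought (R) centre becomes the (S) aryl ether centre.

Step 2
Reactants: 3 methyl 3-{4-[(2S)-but-3-yn-2-yloxy]-3-methoxyphenyl}propanoate; 4 4-(tert-butyldimethylsilyloxy)-3-methoxybenzaldehyde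
Product: 7 methyl 3-{4-[(2S,3E)-5-hydroxy-5-(3-methoxy-4-TBSO-phenyl)pent-3-en-2-yl]oxy-3-methoxyphenyl}propanoate (C5 epimers about 1:1), via alkenylzirconocene chloride 5 (not isolated), via alkenyl(methyl)zinc 6 (not isolated)
Conditions: Cp2Zr(H)Cl (1.15 equiv), CH2Cl2, rt; Me2Zn (1.15 equiv), −65 °C; then 4, 0 °C; aq. NH4Cl
Reagents that add atoms: none
Why: Syn hydrozirconation of the terminal alkyne (faster than ester reduction) fixes the E geometry, and Zr‑to‑Zn transmetalation followed by 1,2‑addition to the aldehyde (Wipf protocol) gives the allylic alcohol, whose new carbinol centre is uncontrolled on purpose because it is erased in step 4.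

Step 3
Reactants: 7 the allylic alcohol from step 2
Product: 8 methyl 3-{3-methoxy-4-[(2S,3E)-5-(3-methoxy-4-TBSO-phenyl)-5-TBSO-pent-3-en-2-yl]oxyphenyl}propanoate (C5 epimers)
Conditions: TBSCl, imidazole, DMF, rt
Reagents that add atoms: tert-butyldimethylsilyl chloride, CC(C)(C)[Si](C)(C)Cl
Why: Standard silylation masks the doubly activated carbinol against ionisation in the thermal step and turns it into the leaving group for the later ring closure.

Step 4
Reactants: 8 the bis‑silyl allyl aryl ether from step 3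
Product: 11 methyl 3-{(2R,3R)-7-methoxy-2-(3-methoxy-4-TBSO-phenyl)-3-[(E)-prop-1-enyl]-2,3-dihydro-1-benzofuran-5-yl}propanoate (2,3-trans), via ortho-dienone 9 (not isolated), via rearranged phenol 10 (not isolated)
Conditions: 1,2-dichlorobenzene, 180 °C, 3 h; then cool to 0 °C, CH2Cl2, TsOH·H2O (10 mol%), 0 °C to rt
Reagents that add atoms: none
Why: The aromatic Claisen [3,3]‑sigmatropic rearrangement runs through a chair transition state with the methyl group equatorial, so the (S) C–O centre is transferred suprafacially to the new benzylic C3 centre together with an E‑propenyl group; the acid then ionises the p‑silyloxybenzylic silyl ether and the neighbouring phenol closes the five‑membered ring, C3 directing the aryl group trans (kinetic and thermodynamic preference) to set C2 as R whichever C5 epimer was used.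

Step 5
Reactants: 11 the dihydrobenzofuran methyl ester from step 4
Product: 12 3-{(2R,3R)-7-methoxy-2-(3-methoxy-4-TBSO-phenyl)-3-[(E)-prop-1-enyl]-2,3-dihydro-1-benzofuran-5-yl}propan-1-ol
Conditions: i-Bu2AlH (2.5 equiv), CH2Cl2, −78 to 0 °C; aq. potassium sodium tartrate
Reagents that add atoms: none
Why: Hydride reduction of the only ester gives the C9' primary alcohol, and the aryl silyl ether and the alkene are inert to i-Bu2AlH at low temperature.

Step 6
Reactants: 12 the C9' alcohol from step 5; 13 (diphenoxyphosphoryl)acetic acid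
Product: 14 3-{(2R,3R)-7-methoxy-2-(3-methoxy-4-TBSO-phenyl)-3-[(E)-prop-1-enyl]-2,3-dihydro-1-benzofuran-5-yl}propyl 2-(diphenoxyphosphoryl)acetate
Conditions: DCC, DMAP (cat.), CH2Cl2, 0 °C to rt
Reagents that add atoms: none
Why: Steglich esterification installs the Ando phosphonoacetate, a latent (Z)‑feruloyl group that, unlike a cinnamate, survives the ozonolysis that follows.

Step 7
Reactants: 14 the phosphonoacetate from step 6
Product: 16 3-{(2R,3S)-3-(hydroxymethyl)-7-methoxy-2-(3-methoxy-4-TBSO-phenyl)-2,3-dihydro-1-benzofuran-5-yl}propyl 2-(diphenoxyphosphoryl)acetate, via secondary ozonide 15 (not isolated)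
Conditions: O3, CH2Cl2, −78 °C (Sudan Red 7B endpoint); then BH3·SMe2, −78 °C to rt
Reagents that add atoms: ozone, [O-][O+]=O
Why: Criegee ozonolysis of the only C=C, followed by direct borane reduction of the ozonide, gives the C9 alcohol without ever freeing the epimerisable α‑aryl aldehyde and without alkoxide that would attack the P–OPh groups; C3 is untouched and only its descriptor changes (R to S) through the priority switch.

Step 8
Reactants: 17 (E)-4-hydroxycinnamic acid (p-coumaric acid)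
Product: 19 (E)-3-[4-(tert-butyldimethylsilyloxy)phenyl]prop-2-enoic acid, via bis-silyl derivative 18 (not isolated)
Conditions: TBSCl (2.4 equiv), imidazole, DMF, rt; then AcOH/THF/H2O, rt
Reagents that add atoms: tert-butyldimethylsilyl chloride, CC(C)(C)[Si](C)(C)Cl
Why: Exhaustive silylation followed by selective hydrolysis of the far more labile silyl ester leaves the aryl silyl ether and the E alkene intact.

Step 9
Reactants: 16 the C9 alcohol from step 7; 19 the silyl‑protected coumaric acid from step 8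
Product: 20 {(2R,3S)-5-[3-(2-(diphenoxyphosphoryl)acetoxy)propyl]-7-methoxy-2-(3-methoxy-4-TBSO-phenyl)-2,3-dihydro-1-benzofuran-3-yl}methyl (E)-3-(4-TBSO-phenyl)prop-2-enoate
Conditions: DCC, DMAP (cat.), CH2Cl2, 0 °C to rt
Reagents that add atoms: none
Why: Steglich esterification of the only free hydroxyl installs the (E)‑coumaroyl ester; no free phenol is present to compete.

Step 10
Reactants: 20 the phosphonoacetate/coumarate diester from step 9; 4 4-(tert-butyldimethylsilyloxy)-3-methoxybenzaldehyde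
Product: 21 tris-O-TBS ether of the target (Z-feruloyl at C9', E-coumaroyl at C9)
Conditions: NaH (1.05 equiv), THF, 0 °C; then 4, −78 to −20 °C, dark
Reagents that add atoms: none
Why: In the Ando variant of the Horner–Wadsworth–Emmons reaction the electron‑poor diaryl phosphonate collapses rapidly from the kinetically formed adduct to the Z enoate (typically at least 9:1 with aryl aldehydes, the minor E isomer being removed by chromatography), and the phosphonate CH2 is the only acidic site in 20.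

Step 11
Reactants: 21 the tris‑TBS ether from step 10
Product: 22 the target, [(2R,3S)-2-(4-hydroxy-3-methoxyphenyl)-7-methoxy-5-{3-[(Z)-feruloyloxy]propyl}-2,3-dihydro-1-benzofuran-3-yl]methyl (E)-4-hydroxycinnamate
Conditions: Bu4NF (3.3 equiv), AcOH (3.5 equiv), THF, 0 °C, dark
Reagents that add atoms: none
Why: Buffered fluoride cleaves the three aryl silyl ethers within minutes while leaving both cinnamate esters, the Z alkene and the stereocentres untouched.

**Compound list**
1 | methyl 3-(4-hydroxy-3-methoxyphenyl)propanoate | COC(=O)CCc1ccc(O)c(OC)c1 | starting material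
2 | (R)-but-3-yn-2-ol | C[C@@H](O)C#C | starting material
3 | methyl 3-{4-[(2S)-but-3-yn-2-yloxy]-3-methoxyphenyl}propanoate | COC(=O)CCc1ccc(O[C@@H](C)C#C)c(OC)c1 | intermediate
4 | 4-(tert-butyldimethylsilyloxy)-3-methoxybenzaldehyde | COc1cc(C=O)ccc1O[Si](C)(C)C(C)(C)C | starting material
5 | chlorobis(cyclopentadienyl){(1E,3S)-3-[2-methoxy-4-(3-methoxy-3-oxopropyl)phenoxy]but-1-enyl}zirconium (Cp rings drawn σ-bonded) | COC(=O)CCc1ccc(O[C@@H](C)/C=C/[Zr](Cl)(C2C=CC=C2)C2C=CC=C2)c(OC)c1 | intermediate (not isolated)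
6 | methyl{(1E,3S)-3-[2-methoxy-4-(3-methoxy-3-oxopropyl)phenoxy]but-1-enyl}zinc | COC(=O)CCc1ccc(O[C@@H](C)/C=C/[Zn]C)c(OC)c1 | intermediate (not isolated)
7 | methyl 3-{4-[(2S,3E)-5-hydroxy-5-(3-methoxy-4-TBSO-phenyl)pent-3-en-2-yl]oxy-3-methoxyphenyl}propanoate, C5 epimers | COC(=O)CCc1ccc(O[C@@H](C)/C=C/C(O)c2ccc(O[Si](C)(C)C(C)(C)C)c(OC)c2)c(OC)c1 | intermediate
8 | 5-O-TBS ether of 7, C5 epimers | COC(=O)CCc1ccc(O[C@@H](C)/C=C/C(O[Si](C)(C)C(C)(C)C)c2ccc(O[Si](C)(C)C(C)(C)C)c(OC)c2)c(OC)c1 | intermediate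
9 | ortho-dienone: (6S)-2-methoxy-4-(3-methoxy-3-oxopropyl)-6-[(2R,3E)-1-(3-methoxy-4-TBSO-phenyl)-1-TBSO-pent-3-en-2-yl]cyclohexa-2,4-dien-1-one | COC(=O)CCC1=C[C@@H]([C@@H](/C=C/C)C(O[Si](C)(C)C(C)(C)C)c2ccc(O[Si](C)(C)C(C)(C)C)c(OC)c2)C(=O)C(OC)=C1 | intermediate (not isolated)
10 | methyl 3-{4-hydroxy-3-methoxy-5-[(2R,3E)-1-(3-methoxy-4-TBSO-phenyl)-1-TBSO-pent-3-en-2-yl]phenyl}propanoate, C1 epimers | COC(=O)CCc1cc(OC)c(O)c(c1)[C@@H](/C=C/C)C(O[Si](C)(C)C(C)(C)C)c1ccc(O[Si](C)(C)C(C)(C)C)c(OC)c1 | intermediate (not isolated)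
11 | methyl 3-{(2R,3R)-7-methoxy-2-(3-methoxy-4-TBSO-phenyl)-3-[(E)-prop-1-enyl]-2,3-dihydro-1-benzofuran-5-yl}propanoate (trans) | COC(=O)CCc1cc(OC)c2c(c1)[C@@H](/C=C/C)[C@H](c1ccc(O[Si](C)(C)C(C)(C)C)c(OC)c1)O2 | intermediate
12 | 3-{(2R,3R)-7-methoxy-2-(3-methoxy-4-TBSO-phenyl)-3-[(E)-prop-1-enyl]-2,3-dihydro-1-benzofuran-5-yl}propan-1-ol | OCCCc1cc(OC)c2c(c1)[C@@H](/C=C/C)[C@H](c1ccc(O[Si](C)(C)C(C)(C)C)c(OC)c1)O2 | intermediate
13 | (diphenoxyphosphoryl)acetic acid | OC(=O)CP(=O)(Oc1ccccc1)Oc1ccccc1 | starting material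
14 | 2-(diphenoxyphosphoryl)acetate ester of 12 | O=C(CP(=O)(Oc1ccccc1)Oc1ccccc1)OCCCc1cc(OC)c2c(c1)[C@@H](/C=C/C)[C@H](c1ccc(O[Si](C)(C)C(C)(C)C)c(OC)c1)O2 | intermediate
15 | secondary ozonide of 14 (5-methyl-1,2,4-trioxolan-3-yl at C3, trioxolane centres mixed, ring centres as in 14) | O=C(CP(=O)(Oc1ccccc1)Oc1ccccc1)OCCCc1cc(OC)c2c(c1)[C@@H](C1OC(C)OO1)[C@H](c1ccc(O[Si](C)(C)C(C)(C)C)c(OC)c1)O2 | intermediate (not isolated)
16 | 3-{(2R,3S)-3-(hydroxymethyl)-7-methoxy-2-(3-methoxy-4-TBSO-phenyl)-2,3-dihydro-1-benzofuran-5-yl}propyl 2-(diphenoxyphosphoryl)acetate | O=C(CP(=O)(Oc1ccccc1)Oc1ccccc1)OCCCc1cc(OC)c2c(c1)[C@@H](CO)[C@H](c1ccc(O[Si](C)(C)C(C)(C)C)c(OC)c1)O2 | intermediate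
17 | (E)-4-hydroxycinnamic acid | OC(=O)/C=C/c1ccc(O)cc1 | starting material
18 | tert-butyldimethylsilyl (E)-3-[4-(tert-butyldimethylsilyloxy)phenyl]prop-2-enoate | CC(C)(C)[Si](C)(C)OC(=O)/C=C/c1ccc(O[Si](C)(C)C(C)(C)C)cc1 | intermediate (not isolated)
19 | (E)-3-[4-(tert-butyldimethylsilyloxy)phenyl]prop-2-enoic acid | OC(=O)/C=C/c1ccc(O[Si](C)(C)C(C)(C)C)cc1 | intermediate
20 | (E)-4-TBSO-cinnamate ester (at C9) of 16 | O=C(CP(=O)(Oc1ccccc1)Oc1ccccc1)OCCCc1cc(OC)c2c(c1)[C@@H](COC(=O)/C=C/c1ccc(O[Si](C)(C)C(C)(C)C)cc1)[C@H](c1ccc(O[Si](C)(C)C(C)(C)C)c(OC)c1)O2 | intermediate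
21 | tris-O-TBS ether of the target | COc1cc(/C=C\C(=O)OCCCc2cc(OC)c3c(c2)[C@@H](COC(=O)/C=C/c2ccc(O[Si](C)(C)C(C)(C)C)cc2)[C@H](c2ccc(O[Si](C)(C)C(C)(C)C)c(OC)c2)O3)ccc1O[Si](C)(C)C(C)(C)C | intermediate
22 | CNP0267960.2, (2R,3S)-trans | COc1cc(/C=C\C(=O)OCCCc2cc(OC)c3c(c2)[C@@H](COC(=O)/C=C/c2ccc(O)cc2)[C@H](c2ccc(O)c(OC)c2)O3)ccc1O | target

**Totals**
Total steps: 11. Longest linear sequence: 10 (steps 1–7 and 9–11; step 8 is a one‑step side branch).

**Three steps most likely to fail, with fallbacks**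

Step 4 (Claisen rearrangement and ring closure). The γ‑branched allyl terminus slows the [3,3] shift. At 180 °C the free phenol 10 can enter the abnormal Claisen pathway (spirocyclopropyl dienone), which would erode C3, and the benzylic cation of the acid stage can lose H‑3. The fallback sets out from 8 and comes back at 11. Compound 8 is heated in 1,2‑dichlorobenzene with N,O‑bis(trimethylsilyl)acetamide, so the rearranged phenol is captured as soon as it forms as the aryl trimethylsilyl ether of 10 F2, which cannot undergo the abnormal rearrangement and is isolated. F2 is then stirred with TsOH·H2O in wet CH2Cl2 at 0 °C (BF3·OEt2 at −78 °C if elimination shows up), where the O–SiMe3 bond is cleaved first and the phenol closes onto the benzylic position to give 11.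

Step 2 (one‑pot hydrozirconation, transmetalation, addition). The electron‑rich aldehyde may add sluggishly to the alkenylzinc, and the ester limits the excess of hydride reagent. The fallback sets out from 3 and comes back at 7. Hydrozirconation of 3 with Cp2Zr(H)Cl is quenched with I2 to give the isolable (E)‑vinyl iodide F1. F1 is then coupled with aldehyde 4 under Nozaki–Hiyama–Kishi conditions (CrCl2, NiCl2 cat., DMSO, rt), which tolerate the ester and the aryl silyl ether, to give 7.

Step 7 (ozonolysis with borane work‑up). Ozone may attack the two electron‑rich arenes, or the ozonide may be reduced incompletely next to the activated phosphonoacetate. The fallback sets out from 14 and comes back at 16. Dihydroxylation of 14 (OsO4 cat., N‑methylmorpholine N‑oxide, acetone/H2O) gives the vicinal diol F3. NaIO4 in THF/H2O cleaves F3 to the 3‑formyl dihydrobenzofuran F4, whose only accessible epimerisation returns the trans isomer. F4 is reduced at once with BH3·SMe2 at 0 °C to give 16.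

**Further compounds**
F1 | step 2 | methyl 3-{4-[(2S,3E)-4-iodobut-3-en-2-yl]oxy-3-methoxyphenyl}propanoate | COC(=O)CCc1ccc(O[C@@H](C)/C=C/I)c(OC)c1
F2 | step 4 | aryl trimethylsilyl ether of 10: methyl 3-{3-methoxy-5-[(2R,3E)-1-(3-methoxy-4-TBSO-phenyl)-1-TBSO-pent-3-en-2-yl]-4-(trimethylsilyloxy)phenyl}propanoate | COC(=O)CCc1cc(OC)c(O[Si](C)(C)C)c(c1)[C@@H](/C=C/C)C(O[Si](C)(C)C(C)(C)C)c1ccc(O[Si](C)(C)C(C)(C)C)c(OC)c1
F3 | step 7 | 1,2-dihydroxypropyl analogue of 14 (diol centres mixed) | O=C(CP(=O)(Oc1ccccc1)Oc1ccccc1)OCCCc1cc(OC)c2c(c1)[C@@H](C(O)C(C)O)[C@H](c1ccc(O[Si](C)(C)C(C)(C)C)c(OC)c1)O2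
F4 | step 7 | 3-formyl analogue of 16 (2,3-trans) | O=C(CP(=O)(Oc1ccccc1)Oc1ccccc1)OCCCc1cc(OC)c2c(c1)[C@@H](C=O)[C@H](c1ccc(O[Si](C)(C)C(C)(C)C)c(OC)c1)O2
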